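Compound numbers are those of the steps below. The ring is numbered C1 (CH–OAc), C2 (CH–OBz), C3=C4, C5 (CH–OH), C6 (C–OH) and C7 (the CH2–OBz carbon on C6); the systematic names in the compound list use IUPAC locants instead.

## Analysis of the target

Compound 12 is a single cyclohexene ring with one exocyclic carbon, and five of its seven skeletal carbons carry oxygen. C1, C2, C5 and C6 are stereogenic (1S,2R,5S,6R in the working numbering), and C6 is a fully substituted carbinol. The C1 acetate and the C6 hydroxyl lie on one face; the C2 benzoate, the C5 hydroxyl and C7 lie on the other. C1/C2 is therefore trans, C1–O/C6–O is cis and C5/C6 is a trans diol. Three esters beside two free hydroxyls invite acyl migration (C1 acetate to the cis C6–OH, C7 benzoate to C5–OH or C6–OH), and the C2 and C5 oxygens are allylic and can ionise or transpose. Every precursor at the diene oxidation level can aromatise by losing water, silanol or benzoic acid. The difficulty is not the skeleton but placing four stereocentres, one of them quaternary, and telling five oxygens apart (one acetate, two benzoates, two free). The strategy reads the C5/C6 trans diol as a hydrated C5–C6 epoxide, and that epoxide as an oxidised C5=C6 alkene. What is left is a cyclohexa-1,3-diene C3=C4–C5=C6 with C7 on the terminus C6 and a trans-dioxygenated sp3 pair C1–C2, which is the pattern a 2-pyrone with a C3 carboxylate gives with a 1,2-dioxygenated alkene after decarboxylation.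

## Retrosynthetic reasoning

**12 to 11.** The C5–OH bond is cut and the C5 and C6 oxygens are folded back into an oxirane on the face of the C1 oxygen. Hydration at the allylic carbon C5 with inversion gives the trans C5/C6 diol and leaves the C6–O bond untouched. The cut is made here because the epoxide keeps the C5 and C6 oxygens masked while the C1 oxygen is acylated.

**11 to 10.** The acetate is removed. In 10 the C1 hydroxyl is the only free hydroxyl, so the acetate can be placed without any selectivity question. That would not be true after the epoxide is opened.

**10 to 9.** The two C–O bonds of the oxirane are cut, giving the diene 9 with a free C1 hydroxyl. Forward, that hydroxyl must steer a peracid to the neighbouring trisubstituted C5=C6 alkene and to its own face. This sets C6 directly and, through the later inversion, C5.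

**9 to 5.** Only functional-group changes are undone: the C2 benzoate (9 to 8), the two silyl ethers (8 to 7), the C7 benzoate (7 to 6) and the reduction of the ester that becomes C7 (6 to 5). The order puts the C7 benzoate on while C1–O and C2–O are still silylated. The only selectivity demanded is C2–OH over C1–OH in the diol 8.

**5 to 2 and 3 (via 4).** The bonds C6–C1 and C3–C2 are cut. This disconnection removes the whole carbocycle and both carbinol centres C1 and C2 in one operation and leads to two achiral pieces: pyrone 3, which brings C3–C6 and C7, and the symmetric E alkene 2, which brings C1 and C2. Forward, a [4+2] addition must pass the E geometry on as the trans C1/C2 relation and must select one face of 2. The bicyclic lactone 4 then loses its lactone bridge by cycloreversion to leave the diene 5. Cutting elsewhere (C1–C6 alone, or a C–O bond) would not form the ring and two stereocentres together.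

**2 to 1.** The enol O–Si bond is cut. Enol silylation of the commercial silyloxy aldehyde 1 gives 2 in one step.

## Alternatives that were turned down

**Alternative 1: desymmetrising oxa-Michael addition on a para-quinol.**
- Disconnection: the C1–O bond, leading to the achiral dienone A1 (4-(benzoyloxymethyl)-4-hydroxycyclohexa-2,5-dienone).
- Forward key step: A1 and PhB(OH)2 form a boronate hemiester on the C6 hydroxyl. A chiral amine–thiourea catalyst directs its B–OH oxygen onto C1 of one of the two enantiotopic enone arms, giving the cis-fused dioxaborolane enone A2.
- For it: the absolute configuration comes from an organocatalyst acting on a flat, easily made substrate. The quaternary C6 and the cis C1–O/C6–O pair are fixed at once and leave the step protected. On these two points it is stronger than the chosen route, which reaches C6 only at step 7 by substrate control.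
- Against it: A2 has a C3 ketone and a C4=C5 alkene. The C2 oxygen is still missing and must be introduced trans to C1–O by α-oxygenation next to a β-alkoxy ketone that can eliminate. The unsaturation must then be moved to C3=C4 with a new C5–OH trans to C6–O (epoxidation and Wharton-type transposition, or reduction and allylic shift). Each of these carries its own facial question, and the sequence after the key step is clearly longer.
- Comparison: the chosen route delivers the ring, C1 and C2 and the correct diene oxidation pattern in one step, so that only one oxidation and one hydration remain.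

**Alternative 2: SmI2 pinacol closure of an acyclic keto-aldehyde.**
- Disconnection: the C1–C6 bond, leading to the (Z)-configured keto-aldehyde A3.
- Forward key step: SmI2 couples the C1 aldehyde with the C6 ketone through a chelated diketyl, giving the cis C1,C6-diol A4.
- For it: the cis diol is the normal outcome of such closures, C2 and C5 are carried in from the chain, and all five oxygens arrive orthogonally protected. The endgame is protecting-group exchange only, and on oxygen differentiation it is stronger than the chosen route.
- Against it: A3 needs a long linear build (two stereocentres, a Z alkene, two different termini). Its α-alkoxy aldehyde can epimerise and its skipped alkene can move into conjugation. Divalent samarium also cleaves α-alkoxy ketones reductively, and C6 has such oxygens on both sides. The face of ring closure relative to C2 and C5 is under substrate control only.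
- Comparison: on step count and on the chemoselectivity of the key step it is weaker. The chosen route offers convergence from two achiral components.

**Alternative 3: biomimetic hydroxyl-directed epoxidation as the key step.**
- Disconnection: the C5–O and C6–O bonds of the epoxide, leading to the dienyl trans-diol monoester A5.
- Forward key step: a peracid hydrogen-bonded to the C1 hydroxyl epoxidises C5=C6 on the same face, giving A6.
- For it: it follows the likely biogenesis, sets the quaternary centre in one reliable reaction and leaves a two-step endgame.
- Against it: as a strategy it makes neither the ring nor C1 and C2. The aromatisation-prone, enantiopure diene A5 has to come from somewhere else.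
- Comparison: A5 and A6 have the structures of 9 and 10, and the same transformation is step 7 of the chosen route. On setting C5 and C6 the two are equal. The chosen strategy adds a short, enantioselective source of the diene.

Key step: step 2

Assumption 1: (tert-butyldimethylsilyloxy)acetaldehyde 1 and pyrone 3 are taken as commercial.
Assumption 2: the sense of induction of the Yb(OTf)3–BINOL catalyst with alkene 2 cannot be predicted with certainty. The ligand enantiomer used would be the one that proved to favour the (5R,6R)-diene 5.

## Route

Step 1
Reactants: 1 (tert-butyldimethylsilyloxy)acetaldehyde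
Product: 2 (E)-1,2-bis(tert-butyldimethylsilyloxy)ethene
Conditions: TBSOTf, Et3N, CH2Cl2, 0 °C → rt; E isomer separated from Z (Et3N-deactivated SiO2, hexane, or fractional distillation)
Reagents that add atoms: tert-butyldimethylsilyl triflate, CC(C)(C)[Si](C)(C)OS(=O)(=O)C(F)(F)F
Why: Soft enolisation (O-silylation of the aldehyde, then deprotonation by the amine) is the standard route to aldehyde silyl enol ethers and should give both geometric isomers, which are configurationally stable and differ in polarity, so the non-polar E isomer can be separated. No stereocentre is formed; only the alkene geometry matters and it is checked before use.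

Step 2
Reactants: 2 (E)-1,2-bis(tert-butyldimethylsilyloxy)ethene; 3 methyl 2-oxo-2H-pyran-3-carboxylate
Product: 5 methyl (5R,6R)-5,6-bis(tert-butyldimethylsilyloxy)cyclohexa-1,3-diene-1-carboxylate, via bicyclic lactone 4 (not isolated)
Conditions: Yb(OTf)3 (10 mol%), BINOL (12 mol%, whichever enantiomer leads to the 5R,6R diene), i-Pr2NEt (25 mol%), 4 Å MS, CH2Cl2, −20 °C → rt; filtration through neutral Al2O3; then NaHCO3 (solid), toluene, 90 °C
Reagents that add atoms: none
Why: This is an inverse-electron-demand Diels–Alder reaction followed by a retro-Diels–Alder loss of CO2; the closest known reaction type is the cycloaddition of 3-carbomethoxy-2-pyrone with enol ethers under chiral Yb(OTf)3–BINOL–amine catalysis, with thermal decarboxylation of the bicyclic lactones to cyclohexa-1,3-dienes. The pyrone binds trivalent ytterbium through its two carbonyl oxygens, which lowers the LUMO of its diene, and the electron-rich alkene 2 adds suprafacially across the two diene termini. The carbocycle is closed by this intermolecular concerted [4+2] addition, which forms C6–C1 and C3–C2 and gives the 2-oxabicyclo[2.2.2]octenone 4; a [4+2] cycloreversion then expels the lactone bridge and leaves the six-membered ring as a 1,3-diene with the ester on its terminus. The trans relation of C1 and C2 is controlled by the E geometry of 2, which a concerted addition passes on unchanged. The absolute configuration is controlled by which face of 2 bonds; that follows from the pyrone face left open by the BINOL ligand together with the Alder endo preference of the silyloxy group on the carbon that bonds to the ester-bearing terminus, and the two lactone diastereomers that arise from the same alkene face converge on the same enantiomer of 5 once the bridgeheads become sp2. There is no regiochemical question because 2 is symmetric. The step needs stereospecificity, which the amine-buffered Lewis acid and the non-ionising solvent should secure by disfavouring a stepwise zwitterionic path, and it needs the silyloxy groups to survive CO2 loss, which is secured by removing the Lewis acid before heating under neutral, base-buffered conditions.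

Step 3
Reactants: 5 methyl (5R,6R)-5,6-bis(tert-butyldimethylsilyloxy)cyclohexa-1,3-diene-1-carboxylate
Product: 6 [(5R,6R)-5,6-bis(tert-butyldimethylsilyloxy)cyclohexa-1,3-dien-1-yl]methanol
Conditions: i-Bu2AlH (2.5 equiv), CH2Cl2, −78 °C; aq. KNaC4H4O6 work-up
Reagents that add atoms: none
Why: 1,2-Reduction of a conjugated ester by i-Bu2AlH at low temperature is reliable and leaves the diene and the silyl ethers alone. The neutral tartrate work-up avoids acid, which would eliminate silanol and aromatise the ring; no stereocentre is touched.

Step 4
Reactants: 6 [(5R,6R)-5,6-bis(tert-butyldimethylsilyloxy)cyclohexa-1,3-dien-1-yl]methanol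
Product: 7 [(5R,6R)-5,6-bis(tert-butyldimethylsilyloxy)cyclohexa-1,3-dien-1-yl]methyl benzoate
Conditions: BzCl, Et3N, DMAP (cat.), CH2Cl2, 0 °C
Reagents that add atoms: benzoyl chloride, O=C(Cl)c1ccccc1
Why: Nucleophile-catalysed acylation of the only free (primary allylic) hydroxyl installs the C7 benzoate while C1–O and C2–O are still silylated, so no selectivity question arises.

Step 5
Reactants: 7 [(5R,6R)-5,6-bis(tert-butyldimethylsilyloxy)cyclohexa-1,3-dien-1-yl]methyl benzoate
Product: 8 [(5R,6R)-5,6-dihydroxycyclohexa-1,3-dien-1-yl]methyl benzoate
Conditions: n-Bu4NF, AcOH (1:1), THF, 0 °C → rt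
Reagents that add atoms: none
Why: Fluoride cleavage of the two secondary silyl ethers; the AcOH buffer keeps the medium near neutral, so the alkoxides do not move the C7 benzoate and the diene diol is not exposed to acid that would dehydrate it to an arene.

Step 6
Reactants: 8 [(5R,6R)-5,6-dihydroxycyclohexa-1,3-dien-1-yl]methyl benzoate
Product: 9 [(5R,6R)-5-(benzoyloxy)-6-hydroxycyclohexa-1,3-dien-1-yl]methyl benzoate
Conditions: BzCl (1.05 equiv), pyridine, CH2Cl2, −40 °C
Reagents that add atoms: benzoyl chloride, O=C(Cl)c1ccccc1
Why: Kinetic monoacylation of a diol: the C2 hydroxyl is flanked by a CH= carbon, whereas the C1 hydroxyl is flanked by the fully substituted C6 with its benzoyloxymethyl group, so the less hindered C2–OH should react first at low temperature with one equivalent of acyl chloride.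

Step 7
Reactants: 9 [(5R,6R)-5-(benzoyloxy)-6-hydroxycyclohexa-1,3-dien-1-yl]methyl benzoate
Product: 10 [(1S,2S,3R,6R)-3-(benzoyloxy)-2-hydroxy-7-oxabicyclo[4.1.0]hept-4-en-1-yl]methyl benzoate
Conditions: mCPBA, CH2Cl2–aq. NaHCO3 (two-phase), 0 °C
Reagents that add atoms: 3-chloroperbenzoic acid, OOC(=O)c1cccc(Cl)c1
Why: Hydroxyl-directed (Henbest) epoxidation: the peracid is hydrogen-bonded to the free C1 hydroxyl and delivers oxygen to the adjacent, more electron-rich trisubstituted C5=C6 alkene on the face of C1–OH, which sets the quaternary centre C6 (O cis to C1–O) and C5. The C3=C4 alkene is disubstituted, deactivated by the allylic benzoate and has no directing group; the bicarbonate phase removes the acid that would open the vinyl epoxide.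

Step 8
Reactants: 10 [(1S,2S,3R,6R)-3-(benzoyloxy)-2-hydroxy-7-oxabicyclo[4.1.0]hept-4-en-1-yl]methyl benzoate
Product: 11 [(1R,2S,3R,6R)-2-acetoxy-3-(benzoyloxy)-7-oxabicyclo[4.1.0]hept-4-en-1-yl]methyl benzoate
Conditions: Ac2O, pyridine, DMAP (cat.), CH2Cl2, 0 °C → rt
Reagents that add atoms: acetic anhydride, CC(=O)OC(C)=O
Why: DMAP-catalysed acetylation of the only free hydroxyl; doing it at the epoxide stage is what distinguishes the C1 oxygen from the C5 and C6 oxygens, which are still tied up in the oxirane.

Step 9
Reactants: 11 [(1R,2S,3R,6R)-2-acetoxy-3-(benzoyloxy)-7-oxabicyclo[4.1.0]hept-4-en-1-yl]methyl benzoate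
Product: 12 [(1R,2S,5R,6S)-6-acetoxy-5-(benzoyloxy)-1,2-dihydroxycyclohex-3-en-1-yl]methyl benzoate
Conditions: HClO4 (cat., 0.1 M aq.), THF–H2O, 0 °C → rt
Reagents that add atoms: water, O
Why: Acid-catalysed hydration of a vinyl epoxide: water attacks the protonated oxirane at the allylic carbon C5 from the face opposite the oxygen, so C5 is inverted (OH trans to C6–OH) while the C6–O bond and the quaternary centre are untouched. Dilute acid at low temperature is used to keep the three esters in place.

## Compound list

1 | (tert-butyldimethylsilyloxy)acetaldehyde | CC(C)(C)[Si](C)(C)OCC=O | starting material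
2 | (E)-1,2-bis(tert-butyldimethylsilyloxy)ethene | CC(C)(C)[Si](C)(C)O/C=C/O[Si](C)(C)C(C)(C)C | intermediate
3 | methyl 2-oxo-2H-pyran-3-carboxylate | COC(=O)C1=CC=COC1=O | starting material
4 | methyl 7,8-trans-7,8-bis(tert-butyldimethylsilyloxy)-3-oxo-2-oxabicyclo[2.2.2]oct-5-ene-4-carboxylate (C8–O, next to the ester bridgehead, anti to the lactone bridge; C7–O syn to it) | COC(=O)[C@@]12C=C[C@@H](OC1=O)[C@@H](O[Si](C)(C)C(C)(C)C)[C@@H]2O[Si](C)(C)C(C)(C)C | intermediate
5 | methyl (5R,6R)-5,6-bis(tert-butyldimethylsilyloxy)cyclohexa-1,3-diene-1-carboxylate | CC(C)(C)[Si](C)(C)O[C@H]1[C@H](O[Si](C)(C)C(C)(C)C)C=CC=C1C(=O)OC | intermediate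
6 | [(5R,6R)-5,6-bis(tert-butyldimethylsilyloxy)cyclohexa-1,3-dien-1-yl]methanol | CC(C)(C)[Si](C)(C)O[C@H]1[C@H](O[Si](C)(C)C(C)(C)C)C=CC=C1CO | intermediate
7 | [(5R,6R)-5,6-bis(tert-butyldimethylsilyloxy)cyclohexa-1,3-dien-1-yl]methyl benzoate | CC(C)(C)[Si](C)(C)O[C@H]1[C@H](O[Si](C)(C)C(C)(C)C)C=CC=C1COC(=O)c1ccccc1 | intermediate
8 | [(5R,6R)-5,6-dihydroxycyclohexa-1,3-dien-1-yl]methyl benzoate | O[C@H]1[C@H](O)C=CC=C1COC(=O)c1ccccc1 | intermediate
9 | [(5R,6R)-5-(benzoyloxy)-6-hydroxycyclohexa-1,3-dien-1-yl]methyl benzoate | O[C@H]1[C@H](OC(=O)c2ccccc2)C=CC=C1COC(=O)c1ccccc1 | intermediate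
10 | [(1S,2S,3R,6R)-3-(benzoyloxy)-2-hydroxy-7-oxabicyclo[4.1.0]hept-4-en-1-yl]methyl benzoate | O[C@H]1[C@H](OC(=O)c2ccccc2)C=C[C@H]2O[C@@]12COC(=O)c1ccccc1 | intermediate
11 | [(1R,2S,3R,6R)-2-acetoxy-3-(benzoyloxy)-7-oxabicyclo[4.1.0]hept-4-en-1-yl]methyl benzoate | CC(=O)O[C@H]1[C@H](OC(=O)c2ccccc2)C=C[C@H]2O[C@@]12COC(=O)c1ccccc1 | intermediate
12 | [(1R,2S,5R,6S)-6-acetoxy-5-(benzoyloxy)-1,2-dihydroxycyclohex-3-en-1-yl]methyl benzoate | CC(=O)O[C@H]1[C@H](OC(=O)c2ccccc2)C=C[C@H](O)[C@]1(O)COC(=O)c1ccccc1 | target

## Step count and least certain steps

Total: 9 steps. Longest linear sequence: 9 steps (1 to 12); pyrone 3 enters at step 2.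

**Step 2 (key step).**
- What may go wrong: the Lewis-acid-activated addition may turn stepwise, so that bond rotation in a zwitterion erodes the transfer of the E geometry. Enantioselectivity may be poor, because the catalyst must control both the pyrone face and which silyloxy group lies endo. The bulky 1,2-disubstituted enol ether may add slowly. Silanol may be eliminated with aromatisation during CO2 loss.
- Fallback: from 2 and 3, the cycloaddition would be run without any Lewis acid (neat or in toluene with mild heating, or under high pressure), where it should be concerted and stereospecific. This gives lactone 4 together with the enantiomeric lactone F1. Heating gives 5 together with the enantiomeric diene F2. Resolution by preparative chromatography on a chiral stationary phase returns to the route at 5.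

**Step 1.**
- What may go wrong: enolisation may favour the isomer with the two oxygens cis, so that 2 is the minor product and its separation is wasteful.
- Fallback: the co-formed (Z)-1,2-bis(tert-butyldimethylsilyloxy)ethene F3 would be used as feedstock. Triplet-sensitised photoisomerisation (acetone or xanthone as sensitiser, hν, pentane) should give a photostationary E/Z mixture, from which 2 is separated and the remainder recycled. The fallback comes back at 2.

**Step 6.**
- What may go wrong: site selectivity between the C1 and C2 hydroxyls may be poor, and the benzoyl group may migrate between them.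
- Fallback: from 8, the order of the two operations is reversed. Buffered mCPBA epoxidation of the diol, directed by the C1 hydroxyl onto the trisubstituted C5=C6 alkene, would give [(1S,2S,3R,6R)-2,3-dihydroxy-7-oxabicyclo[4.1.0]hept-4-en-1-yl]methyl benzoate F4. In F4 the C1 hydroxyl is flanked by the fully substituted oxirane carbon and hydrogen-bonded to the oxirane oxygen, so monobenzoylation (BzCl, pyridine, low temperature) should go to C2–OH and give 10.

**Step 7.**
- What may go wrong: oxygen may be delivered to the wrong alkene or the wrong face, or the acid by-product may open the vinyl epoxide.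
- Fallback: from 6, desilylation (n-Bu4NF, AcOH, THF) would give (1R,2R)-3-(hydroxymethyl)cyclohexa-3,5-diene-1,2-diol F5. Its C5=C6 alkene is flanked by two allylic hydroxyls (C1–OH and C7–OH), which suits a metal-alkoxide-bound epoxidation with VO(acac)2 (cat.) and t-BuOOH in CH2Cl2. Oxygen is delivered cis to the C1 hydroxyl under non-acidic conditions, giving (1S,2S,3R,6R)-1-(hydroxymethyl)-7-oxabicyclo[4.1.0]hept-4-ene-2,3-diol F6. Dibenzoylation with two equivalents of BzCl (primary C7–OH, then the less hindered C2–OH) returns to the route at 10.

**Step 9.**
- What may go wrong: water may be captured at C3 with allylic shift instead of at C5. The C7 benzoate may participate at C5 and end up on the C5 oxygen. The acetate may migrate to the C6 hydroxyl.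
- Fallback: from 11, the epoxide would be opened under anhydrous conditions with 4-methoxybenzyl alcohol and catalytic BF3·OEt2 in CH2Cl2 at −40 °C. Anti attack at C5 would give [(1R,2S,5R,6S)-6-acetoxy-5-(benzoyloxy)-1-hydroxy-2-(4-methoxybenzyloxy)cyclohex-3-en-1-yl]methyl benzoate F7. Oxidative removal of the ether (DDQ, CH2Cl2–pH 7 buffer) then gives 12 without exposing the esters to aqueous acid.

## Further compounds

F1 | step 2 | enantiomer of bicyclic lactone 4 | COC(=O)[C@]12C=C[C@H](OC1=O)[C@H](O[Si](C)(C)C(C)(C)C)[C@H]2O[Si](C)(C)C(C)(C)C
F2 | step 2 | methyl (5S,6S)-5,6-bis(tert-butyldimethylsilyloxy)cyclohexa-1,3-diene-1-carboxylate | CC(C)(C)[Si](C)(C)O[C@@H]1[C@@H](O[Si](C)(C)C(C)(C)C)C=CC=C1C(=O)OC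
F3 | step 1 | (Z)-1,2-bis(tert-butyldimethylsilyloxy)ethene | CC(C)(C)[Si](C)(C)O/C=C\O[Si](C)(C)C(C)(C)C
F4 | step 6 | [(1S,2S,3R,6R)-2,3-dihydroxy-7-oxabicyclo[4.1.0]hept-4-en-1-yl]methyl benzoate | O[C@H]1[C@H](O)C=C[C@H]2O[C@@]12COC(=O)c1ccccc1
F5 | step 7 | (1R,2R)-3-(hydroxymethyl)cyclohexa-3,5-diene-1,2-diol | O[C@H]1[C@H](O)C=CC=C1CO
F6 | step 7 | (1S,2S,3R,6R)-1-(hydroxymethyl)-7-oxabicyclo[4.1.0]hept-4-ene-2,3-diol | O[C@H]1[C@H](O)C=C[C@H]2O[C@@]12CO
F7 | step 9 | [(1R,2S,5R,6S)-6-acetoxy-5-(benzoyloxy)-1-hydroxy-2-(4-methoxybenzyloxy)cyclohex-3-en-1-yl]methyl benzoate | CC(=O)O[C@H]1[C@H](OC(=O)c2ccccc2)C=C[C@H](OCc2ccc(OC)cc2)[C@]1(O)COC(=O)c1ccccc1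
A1 | alternative 1 | 4-(benzoyloxymethyl)-4-hydroxycyclohexa-2,5-dien-1-one | O=C1C=CC(O)(COC(=O)c2ccccc2)C=C1
A2 | alternative 1 | cis-fused 2-phenyl-1,3,2-dioxaborolane across C1–O and C6–O of the C3-keto C4=C5 enone carrying the C7 benzoate | B1(c2ccccc2)O[C@H]3CC(=O)C=C[C@@]3(COC(=O)c2ccccc2)O1
A3 | alternative 2 | (Z)-5-(tert-butyldimethylsilyloxy)-2,7-bis(4-methoxybenzyloxy)-6-oxohept-3-enal, configured at C2 and C5 as in 12 | O=C[C@H](OCc1ccc(OC)cc1)/C=C\[C@H](O[Si](C)(C)C(C)(C)C)C(=O)COCc1ccc(OC)cc1
A4 | alternative 2 | cis-C1,C6-diol cyclohexene with C2 and C7 4-methoxybenzyl ethers and C5 silyl ether, configured at C1, C2, C5 and C6 as in 12 | O[C@H]1[C@H](OCc2ccc(OC)cc2)C=C[C@H](O[Si](C)(C)C(C)(C)C)[C@]1(O)COCc1ccc(OC)cc1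
A5 | alternative 3 | [(5R,6R)-5-(benzoyloxy)-6-hydroxycyclohexa-1,3-dien-1-yl]methyl benzoate (same structure as 9) | O[C@H]1[C@H](OC(=O)c2ccccc2)C=CC=C1COC(=O)c1ccccc1
A6 | alternative 3 | [(1S,2S,3R,6R)-3-(benzoyloxy)-2-hydroxy-7-oxabicyclo[4.1.0]hept-4-en-1-yl]methyl benzoate (same structure as 10) | O[C@H]1[C@H](OC(=O)c2ccccc2)C=C[C@H]2O[C@@]12COC(=O)c1ccccc1
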